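**Retrosynthetic overview**
- The target is the double hydrolysis product of 5-ethoxy-3-hexadecyl-2-isopropoxy-1,4-benzoquinone, which is the oxidation product of the matching hydroquinone.
- Structural basis: ring atoms C1(=O)–C2(OH)–C3(C16H33)–C4(=O) of the quinone are four contiguous carbons that already exist as the four-membered ring of 3-hexadecyl-4-isopropoxycyclobut-3-ene-1,2-dione, so only the C5(OH)=C6(H) pair is missing.
- That pair is delivered as (Z)-2-ethoxyvinyllithium, added to the cyclobutenedione carbonyl next to the isopropoxy carbon. Heating the carbinol cleaves the cyclobutenone C1–C4 bond and joins the former carbonyl carbon to the ethoxy-bearing vinyl carbon (the future C4–C5 bond of the quinone).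
- The cyclobutenedione comes from squaric acid (via diisopropyl squarate) and hexadecylmagnesium bromide; the vinyllithium comes from ethyl vinyl ether by bromination, dehydrobromination and bromine–lithium exchange.
- Ring order: the four-membered ring is bought; the single six-membered carbocycle is the only ring formed, in the thermolysis.

Key step: step 8

Remark on the chemistry: the target has no stereocentres, and the organometallic reagents 4 and 10 are handled as solutions and used directly.

**Step 1**
Reactants: 1 squaric acid
Product: 2 diisopropyl squarate (3,4-diisopropoxycyclobut-3-ene-1,2-dione)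
Conditions: i-PrOH (excess), toluene (or benzene), reflux, Dean–Stark water removal
Reagents that add atoms: propan-2-ol, CC(C)O
Why: Squaric acid is a strong vinylogous acid that catalyses its own Fischer-type esterification, and continuous azeotropic removal of water drives both hydroxyls to the isopropyl vinylogous ester; no stereocentre is involved.

**Step 2**
Reactants: 3 1-bromohexadecane
Product: 4 hexadecylmagnesium bromide (titrated THF solution)
Conditions: Mg turnings, I2 (cat.), THF, 40–60 °C, slow addition of the bromide
Reagents that add atoms: magnesium, [Mg]
Why: Grignard formation by insertion of magnesium into the primary C–Br bond is routine for long-chain alkyl bromides, and slow addition keeps Wurtz coupling low.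

**Step 3**
Reactants: 2 diisopropyl squarate; 4 hexadecylmagnesium bromide
Product: 6 3-hexadecyl-4-isopropoxycyclobut-3-ene-1,2-dione, via diisopropoxy carbinol adduct 5 (not isolated)
Conditions: 4 (1.05 equiv) added to 2, THF, −78 → −30 °C; then 6 M aq HCl, 0 °C → rt; chromatography
Reagents that add atoms: water, O (from the aqueous acid; it supplies the new carbonyl oxygen when the ionised carbinol is rehydrated)
Why: Grignard 1,2-addition to one of the two equivalent squarate carbonyls stops at the mono-adduct because the remaining carbonyl is a deactivated vinylogous ester, and acid then ionises the tertiary carbinol to a dialkoxy-stabilised allyl cation that takes up water at the distal alkoxy carbon and loses isopropanol (squarate 1,2-addition followed by acid rearrangement), leaving no stereocentre.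

**Step 4**
Reactants: 7 ethyl vinyl ether
Product: 8 1,2-dibromo-1-ethoxyethane (racemic, used crude)
Conditions: Br2 (1.0 equiv), pentane, −78 °C
Reagents that add atoms: bromine, BrBr
Why: Electrophilic addition of bromine to the electron-rich enol ether double bond is fast and clean at low temperature; the single stereocentre of the α-bromo ether is racemic and is removed in the next step.

**Step 5**
Reactants: 8 1,2-dibromo-1-ethoxyethane
Product: 9 (Z)-1-bromo-2-ethoxyethene
Conditions: N,N-diethylaniline, 90–100 °C; fractional distillation under reduced pressure
Reagents that add atoms: none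
Why: The α-bromo ether ionises readily to a bromomethyl oxocarbenium ion and the amine removes the adjacent proton (E1-type dehydrobromination); the Z isomer should be the favoured geometry and is freed from the minor E isomer by fractional distillation.

**Step 6**
Reactants: 9 (Z)-1-bromo-2-ethoxyethene
Product: 10 (Z)-2-ethoxyvinyllithium (solution kept at −78 °C and used at once)
Conditions: n-BuLi (0.95 equiv relative to 9), THF, −78 °C
Reagents that add atoms: n-butyllithium, [Li]CCCC
Why: Bromine–lithium exchange on a vinyl bromide proceeds with retention of alkene geometry, and the Z reagent is held by internal O–Li coordination with Li and OEt syn, which disfavours β-elimination of lithium ethoxide at −78 °C.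

**Step 7**
Reactants: 6 3-hexadecyl-4-isopropoxycyclobut-3-ene-1,2-dione; 10 (Z)-2-ethoxyvinyllithium
Product: 11 4-[(Z)-2-ethoxyethenyl]-2-hexadecyl-4-hydroxy-3-isopropoxycyclobut-2-en-1-one (racemic, crude)
Conditions: 6 in THF added to 10 (1.2 equiv), THF, −78 °C; sat. aq NaHCO3 quench at −78 °C; Et2O extraction, drying over K2CO3, cold concentration, no acid contact
Reagents that add atoms: none
Why: 1,2-Addition of an alkenyllithium to a 3-alkyl-4-alkoxycyclobutenedione occurs at C1, the carbonyl attached to the isopropoxy-bearing carbon, because C2 is the electron-rich vinylogous ester carbonyl; the new carbinol stereocentre forms racemic without control, which is harmless because it is erased in step 8.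

**Step 8**
Reactants: 11 4-[(Z)-2-ethoxyethenyl]-2-hexadecyl-4-hydroxy-3-isopropoxycyclobut-2-en-1-one
Product: 14 5-ethoxy-3-hexadecyl-2-isopropoxybenzene-1,4-diol, via dienylketene 12 (not isolated), via cyclohexadienone 13 (not isolated)
Conditions: degassed toluene (0.02–0.05 M), 110 °C, argon, base-washed glassware; p-xylene, 138 °C if conversion is slow
Reagents that add atoms: none
Why: On heating, the cyclobutenone undergoes thermal conrotatory 4π electrocyclic opening of its C1–C4 bond, and the donor hydroxyl on C4 turns outward, so the ethoxyvinyl arm is placed on the same side as the new ketene in dienylketene 12. The ketene carbon then bonds to the ethoxy-bearing vinyl carbon in a thermal disrotatory 6π electrocyclisation, which closes the six-membered carbocycle (the only ring formed), and dienone 13 enolises at once to the aromatic hydroquinone, making the sequence irreversible. The closest known reaction type is the thermal ring expansion of squarate-derived 4-alkenyl-4-hydroxycyclobutenones to hydroquinones (Liebeskind–Moore rearrangement). No stereocentre is created: the racemic carbinol carbon becomes an sp2 ring carbon and the Z-alkene geometry disappears on aromatisation. The ring-forming event needs no regiocontrol, because the connectivity of 11 already places the hexadecyl carbon next to the former ketene carbon and the ethoxy carbon on its other side; what it needs is ring opening in preference to acid-induced 1,3-transposition of the β-hydroxy enol ether, which neutral base-washed glassware and the accelerating isopropoxy and hydroxyl donors should secure.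

**Step 9**
Reactants: 14 5-ethoxy-3-hexadecyl-2-isopropoxybenzene-1,4-diol
Product: 15 5-ethoxy-3-hexadecyl-2-isopropoxycyclohexa-2,5-diene-1,4-dione
Conditions: Ag2O, K2CO3, Et2O, rt (crude 14 used directly)
Reagents that add atoms: none
Why: Electron-rich hydroquinones are oxidised to p-benzoquinones by Ag2O under neutral anhydrous conditions (hydroquinone-to-quinone oxidation), which leaves the two enol ether groups untouched.

**Step 10**
Reactants: 15 5-ethoxy-3-hexadecyl-2-isopropoxycyclohexa-2,5-diene-1,4-dione
Product: 16 3-hexadecyl-2,5-dihydroxycyclohexa-2,5-diene-1,4-dione (target)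
Conditions: 2 M aq NaOH, EtOH, argon, 60–80 °C; then 2 M HCl to pH 1–2; recrystallisation
Reagents that add atoms: sodium hydroxide (aqueous), [Na+].[OH-]; water, O
Why: Each alkoxy group sits on the β-carbon of a quinone enone, so hydroxide displaces it by conjugate addition–elimination (vinylogous ester saponification) to give the base-stable dianion of the dihydroxyquinone, which acid converts into the target.

**Compound list**
1 | squaric acid (3,4-dihydroxycyclobut-3-ene-1,2-dione) | O=C1C(O)=C(O)C1=O | starting material
2 | diisopropyl squarate (3,4-diisopropoxycyclobut-3-ene-1,2-dione) | CC(C)OC1=C(OC(C)C)C(=O)C1=O | intermediate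
3 | 1-bromohexadecane | CCCCCCCCCCCCCCCCBr | starting material
4 | hexadecylmagnesium bromide | CCCCCCCCCCCCCCCC[Mg]Br | intermediate
5 | 4-hexadecyl-4-hydroxy-2,3-diisopropoxycyclobut-2-en-1-one (racemic) | CCCCCCCCCCCCCCCCC1(O)C(OC(C)C)=C(OC(C)C)C1=O | intermediate
6 | 3-hexadecyl-4-isopropoxycyclobut-3-ene-1,2-dione | CCCCCCCCCCCCCCCCC1=C(OC(C)C)C(=O)C1=O | intermediate
7 | ethyl vinyl ether | CCOC=C | starting material
8 | 1,2-dibromo-1-ethoxyethane (racemic) | CCOC(Br)CBr | intermediate
9 | (Z)-1-bromo-2-ethoxyethene | CCO/C=C\Br | intermediate
10 | (Z)-2-ethoxyvinyllithium | CCO/C=C\[Li] | intermediate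
11 | 4-[(Z)-2-ethoxyethenyl]-2-hexadecyl-4-hydroxy-3-isopropoxycyclobut-2-en-1-one (racemic) | CCCCCCCCCCCCCCCCC1=C(OC(C)C)C(O)(/C=C\OCC)C1=O | intermediate
12 | (3Z,5Z)-6-ethoxy-2-hexadecyl-4-hydroxy-3-isopropoxyhexa-1,3,5-trien-1-one (dienylketene) | CCCCCCCCCCCCCCCCC(=C=O)/C(OC(C)C)=C(O)\C=C/OCC | intermediate
13 | 6-ethoxy-2-hexadecyl-4-hydroxy-3-isopropoxycyclohexa-2,4-dien-1-one (racemic) | CCCCCCCCCCCCCCCCC1=C(OC(C)C)C(O)=CC(OCC)C1=O | intermediate
14 | 5-ethoxy-3-hexadecyl-2-isopropoxybenzene-1,4-diol | CCCCCCCCCCCCCCCCc1c(OC(C)C)c(O)cc(OCC)c1O | intermediate
15 | 5-ethoxy-3-hexadecyl-2-isopropoxycyclohexa-2,5-diene-1,4-dione | CCCCCCCCCCCCCCCCC1=C(OC(C)C)C(=O)C=C(OCC)C1=O | intermediate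
16 | 3-hexadecyl-2,5-dihydroxycyclohexa-2,5-diene-1,4-dione (2,5-dihydroxy-3-hexadecyl-1,4-benzoquinone) | CCCCCCCCCCCCCCCCC1=C(O)C(=O)C=C(O)C1=O | target

**Totals**
Total step count: 10.
Longest linear sequence: 7 steps (steps 4 to 10, from ethyl vinyl ether).

**Steps most likely to fail**

1. Step 8. Three processes could divert it:
   - trace acid could trigger allylic ionisation of the tertiary β-hydroxy enol ether, with loss of ethanol to a conjugated aldehyde, before the ring opens;
   - the 6π closure could be slow because the ethoxy group on the Z-vinyl terminus points into the closing triene, letting the ketene be captured by the free hydroxyl or oligomerise;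
   - ethanol could be eliminated from the dienone before it enolises.

   Fallback: it sets out from 6 and 10. The lithium alkoxide formed in their union is silylated in the flask with Me3SiCl at −78 °C before any aqueous contact, to give 4-[(Z)-2-ethoxyethenyl]-2-hexadecyl-3-isopropoxy-4-(trimethylsilyloxy)cyclobut-2-en-1-one F1. With the hydroxyl masked, neither ionisation nor internal ketene capture is open. Heating F1 in toluene or p-xylene should give, by the same electrocyclic sequence, the mono-silylated hydroquinone 6-ethoxy-2-hexadecyl-3-isopropoxy-4-(trimethylsilyloxy)phenol F2. This is oxidatively desilylated with (NH4)2Ce(NO3)6 in aqueous MeCN at 0 °C. The fallback comes back to the route at quinone 15; hydroquinone 14 is bypassed.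

2. Step 7. The vinyllithium could lose lithium ethoxide by β-elimination during generation or transfer, incomplete exchange could leave n-BuLi that adds in its place, and some attack at the vinylogous ester carbonyl could occur.

   Fallback: it sets out from 6. Lithium ethoxyacetylide (ethoxyacetylene, n-BuLi, THF, −78 °C), a thermally robust nucleophile, is added to the same carbonyl to give 4-(ethoxyethynyl)-2-hexadecyl-4-hydroxy-3-isopropoxycyclobut-2-en-1-one F3. Semi-hydrogenation of the alkyne (H2, 1 atm, Pd/CaCO3 poisoned with Pb(OAc)2, quinoline, EtOAc containing a little Et3N) delivers hydrogen syn and should give the Z-enol ether. The fallback comes back to the route at 11.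

3. Step 10. The hydrolysis could stall after the first alkoxy group is lost, because the hydroxyquinone anion deactivates the ring toward a second hydroxide addition and the isopropoxy carbon is flanked by the hexadecyl chain. The electron-rich quinone could also degrade oxidatively in hot alkali.

   Fallback: it sets out from 14, with the oxidation of step 9 omitted. BBr3 in CH2Cl2 (−78 → 0 °C) cleaves both alkyl aryl ethers by alkyl–oxygen scission to give 3-hexadecylbenzene-1,2,4,5-tetrol F4. Stirring F4 in MeOH open to air should autoxidise it to the dihydroxyquinone. The fallback comes back to the route at 16.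

**Further compounds**
F1 | step 8 | 4-[(Z)-2-ethoxyethenyl]-2-hexadecyl-3-isopropoxy-4-(trimethylsilyloxy)cyclobut-2-en-1-one (racemic) | CCCCCCCCCCCCCCCCC1=C(OC(C)C)C(O[Si](C)(C)C)(/C=C\OCC)C1=O
F2 | step 8 | 6-ethoxy-2-hexadecyl-3-isopropoxy-4-(trimethylsilyloxy)phenol | CCCCCCCCCCCCCCCCc1c(OC(C)C)c(O[Si](C)(C)C)cc(OCC)c1O
F3 | step 7 | 4-(ethoxyethynyl)-2-hexadecyl-4-hydroxy-3-isopropoxycyclobut-2-en-1-one (racemic) | CCCCCCCCCCCCCCCCC1=C(OC(C)C)C(O)(C#COCC)C1=O
F4 | step 10 | 3-hexadecylbenzene-1,2,4,5-tetrol | CCCCCCCCCCCCCCCCc1c(O)c(O)cc(O)c1O
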